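The constants of this cycle are hidden, so the flask has to be reckoned from a time read off the earlier runs, which differ in their charge of added ligand.

common to all: starting material 0.050 M; free catalyst 1 mol%

| run | coupling partner | added ligand | remark |
|---|---|---|---|
| blue | 3 equiv | 0.43 mM | run made earlier |
| teal | 3 equiv | 1.7 mM | run made earlier |
| flask | 3.00 equiv | 0.87 mM |  |

- blue (time / min: product / %, starting material / %): 8.00: 14, 82; 15.0: 29, 72; 25.0: 41, 61; 30.0: 49, 52; 40.0: 58, 42
- teal (time / min: product / %, starting material / %): 8.00: 12, 86; 15.0: 26, 76; 25.0: 32, 67; 30.0: 39, 61; 40.0: 47, 52

(scatter of a reading: 1.5 percentage points)

- amounts and yields of released group count crystals too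
- given per volume of solution although it is solid: crystals
- candidate steps: catalyst intermediate C -> catalyst intermediate D; catalyst intermediate B -> released group + catalyst intermediate C; starting material + free catalyst -> catalyst intermediate A; free catalyst + added ligand <-> idle complex; coupling partner + catalyst intermediate A -> catalyst intermediate B; crystals <-> released group; catalyst intermediate D -> free catalyst + product
- no earlier run changes the charge of free catalyst; that part of a forecast is a guess
- no earlier run changes the charge of coupling partner; that part of a forecast is a guess

1. apparent order in free catalyst when 30% of the starting material are converted (percent change of the rate of making product for one percent more free catalyst charged)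
2. apparent order in coupling partner when 30% of the starting material are converted (percent change of the rate of making product for one percent more coupling partner charged)
3. factor on the rate of making product when 30% of the starting material are converted if coupling partner is charged twice over

Take the half-life of starting material, t½, the time in which a first-order loss halves what is left. The last readings give 32.0 min in blue and 42.4 min in teal, so the loss is slower in the run with more added ligand.

Teal read at 25.0 min gives 43.3 min, so its loss stays close to first order in starting material. By 40.0 min coupling partner in teal has lost 15.7% of its charge, so that shape says little about the order in coupling partner, and no earlier run changes that charge: any figure for that order is a guess.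

If added ligand holds catalyst back in proportion to its amount, t½ rises in a straight line with added ligand. The flask, at 0.87 mM, then has a half-life of starting material of 35.6 min, which leaves 37.8% after 50.0 min.

In the flask, 0.87 mM of added ligand faces 0.500 mM of free catalyst, so a larger catalyst charge draws the ligand down further. The order in free catalyst is therefore reckoned here as above one.

The forecast gives 1.02, 0.1 and 1.07: "Coupling partner enters after that step, so its order should be small".

The flask gives 1.2, 0.079 and 1.04, and keeps 38% of its starting material after 50.0 min.

    catalyst intermediate C → catalyst intermediate D (k = 0.0840 s⁻¹)
    catalyst intermediate B → released group + catalyst intermediate C (k = 0.870 s⁻¹)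
    starting material + free catalyst → catalyst intermediate A (k = 1.60 M⁻¹ s⁻¹)
    free catalyst + added ligand ⇌ idle complex (K = 1600 M⁻¹, k = 0.810 M⁻¹ s⁻¹)
    coupling partner + catalyst intermediate A → catalyst intermediate B (k = 2.80 M⁻¹ s⁻¹)
    crystals ⇌ released group, rate k6*(cs6 - [released group]) while solid is left; crystals form when [released group] > cs6 (solubility = 26.0 mM, k = 0.0770 s⁻¹)
    catalyst intermediate D → free catalyst + product (k = 0.930 s⁻¹)

In the flask, added ligand at its charge, by the forward step alone, takes free catalyst with a half-life of 16.4 min, which is shorter than the 35.6 min of starting material. The idle complex, an off-cycle form of the catalyst, holds 8.26% of the catalyst charged after 5.00 min, 27.1% after 25.0 min and 37.0% after 50.0 min.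

(The numbers in the tables come from a simulation for an exercise; noise was put on by code.)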